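**Conventions.** Labdane numbering is used for every compound, including the acyclic ones: ring A = C1–C5 and C10, ring B = C5–C10, side chain C11–C16 on C9, C17 on C8, C18 (4α carbon, oxygenated) and C19 (4β methyl) on C4, C20 on C10. In all bicyclic compounds H-5 is α, H-9 is α and the C20 methyl is β. TBS = tert-butyldimethylsilyl, TES = triethylsilyl, PMB = 4-methoxybenzyl, Bn = benzyl.

## Analysis of the target

Target 37 is a labdane of the normal series, (4R,5R,6S,9S,10R,13Z): a trans-fused decalin with five stereocentres, of which C4 and C10 are quaternary and flank the ring-fusion carbon C5. The β-methyls C19 and C20 are 1,3-diaxial, H-5 is α, the C9 chain is β (equatorial) and the C6 hydroxyl is α (equatorial), peri to the equatorial benzoyloxymethyl carbon C18. Only one of the two carbons on C4 is oxygenated, so C18 and C19 must be told apart at the moment C4 is made. The sensitive groups are the exocyclic C8=C17 alkene (hydrogenation, acid-induced migration), the Z-configured 3-methyl-2-enoic acid (its geometry is kinetic), and a benzoate that has to survive the release of both the C15 acid and the C6 hydroxyl. The difficulty lies in the congested C4–C5–C10 array next to an oxygenated C6, and in the four different oxidation levels at C6, C8, C18 and C15. The feature used here is that C18 at the ester level turns C4=C5 into an (E)-2-methyl-enoate dienophile, C10=C1–C2=C3 is a diene, and the ring B carbons C6–C9 are a four-atom tether between them. The open chain is therefore a 1,7,9-decatriene whose intramolecular Diels–Alder reaction forms C3–C4 and C5–C10, closes rings A and B together and sets C4, C5 and C10.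

## Retrosynthetic reasoning

**Last deprotections (37 from 36 from 35).** The C15 acid is carried as an allyl ester and O6 as a TBS ether. An ordinary alkyl ester could not be hydrolysed next to the benzoate, whereas an allyl ester is removed by zerovalent palladium without touching it. The silyl ether is taken off one step earlier under buffered fluoride conditions.

**C13–C16 and C14–C15 (35 from 33 from 31).** The trisubstituted alkene is cut at its methyl group. Syn addition of a methyl group from copper to ynoate 33 places C12 and C15 on the same side, which is the 13Z geometry. Olefination of a C13 methyl ketone would not be selective. Ynoate 33 comes from terminal alkyne 31 by acylation of its acetylide.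

**C18 benzoate (31 from 30 from 29).** The ester that activated the dienophile is reduced and benzoylated only at this stage. This is after the basic methanol of the alkyne homologation, which a benzoate would not survive, and before any second ester exists.

**C8=C17 (29 from 28 from 27 from 26).** The exocyclic alkene is cut to the C8 ketone, which is methylenated under non-basic conditions. The ketone comes from the C8 silyl ether. This is why O8 carries a TES group and O6 a TBS group: the first can be removed beside the second.

**C13≡C14 (26 from 25 from 24 from 23).** The alkyne is made by one-carbon homologation of aldehyde 25. That reaction supplies C14 only, so the chain on C9 of the cycloadduct must already hold C11, C12 and C13. A benzyl ether on O13 is chosen because its hydrogenolysis coincides with the saturation of C1=C2, which must precede the introduction of C8=C17 and of the alkyne.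

**Key disconnection (23 from 22).** C3–C4 and C5–C10 are cut together. No other pair of cuts removes both rings and both quaternary centres at once while keeping every oxygen at its final position. The forward reaction has to add the trisubstituted enoate C4=C5 across a diene whose terminus C10 is disubstituted, with trans ring fusion and on one diene face.

**C4=C5 (22 from 20 and 21).** The enoate is made last, by Wittig reaction of the α-silyloxy aldehyde 20 with the stabilised ylide 21, which gives the E alkene. Late introduction keeps the ester away from the hydride and organoaluminium steps before it.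

**Diene (18 from 16, then 19 and 20).** C10–C20 and C1–C2 are cut. Syn methyl-metalation of the terminal alkyne 16 puts the metal cis to the new methyl group, so the vinyl unit C2=C3 enters trans to C9. This is the E diene with the tether on the outside that the cycloaddition needs. Removal of the PMB group and oxidation then give 19 and 20.

**C1 (16 from 15 from 14 from 13).** The alkyne carbon C1 is added to aldehyde 15, whose carbonyl carbon C10 was the acyl carbon of the aldol adduct.

**C8–C9 (12 from 10 and 6).** A syn aldol reaction of imide 10 with aldehyde 6 sets C8 and C9. The relationship needed between O8 and C11 is syn in the open chain, which is trans-diequatorial on ring B. A methyl ketone carrying C20 was not used as donor: under boron conditions it would enolise at the methyl group, and a later ketone olefination would not be E-selective. The imide enolises only at C9 and its auxiliary fixes the absolute sense regardless of C6.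

**C6 and C7–C8 (6 from 4 from 3 from 2 from 1).** C6 comes from the chiral pool as glycidol 1. A vinyl nucleophile opens the derived epoxide 2 to form C7–C8, and cleavage of the alkene gives the C8 aldehyde. The PMB ether on O5 is orthogonal to the benzyl ether on O13 and to both silyl ethers.

**Imide (10 from 7 and 8).** Acylation of the auxiliary 8 with acid 7, which brings C9 and C11–C13 with the benzyl ether in place.

## Alternatives that were turned down

**Alternative 1:** Ring B is cut at C7–C8 and C9–C10. The forward step is an intermolecular Diels–Alder reaction between the ring A enol lactone A1, whose lactone bridge C18–O–C6 holds the diene C7=C6–C5=C10 s-cis, and the allenic ester A2, giving tricycle A3.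
- For: it is convergent, C4 is present from the start with C18 and C19 differentiated by the lactone, and the oxygen on C6 directs the ester-bearing carbon to C10. The allene delivers C8=C17 directly. On that point it is stronger than the chosen route, which spends three steps (19–21) on this alkene.
- Against: the C9–C10 bond must form at a fully substituted diene terminus in a bimolecular reaction with a weakly activated acyloxy diene. C9 in A3 is α to an ester and allylic to C8=C17, so it can epimerise and the alkene can move into conjugation. C5 and C6 are left as an enol lactone. Opening it gives a 6-ketone that hydride attacks from the α face, since the β face is covered by C19 and C20, which gives the axial 6β alcohol instead of the 6α alcohol. C11 arrives as an ester and needs reduction and a five-carbon extension.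
- Comparison: the chosen strategy sets C4, C5 and C10 in one intramolecular step (22 to 23) and brings O6 with its configuration from 1, at the cost of a longer linear sequence.

**Alternative 2:** C9–C11 and C10–C1 are cut from a ring B cyclohexenone. A vinylcopper reagent adds to C9 of enone A4 and the enolate is alkylated at C10 by the allylic iodide A5, a masked 3-oxopentyl chain for later annulation of ring A, giving ketone A6.
- For: conjugate addition with enolate trapping is very dependable, the two new groups enter trans to each other with the vinyl anti to the C8 silyloxy group, and the materials are cheap. In predictability of the key step it is stronger than the cycloaddition.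
- Against: it sets only C9 and C10. The annulation that follows gives a C3-keto C4=C5 enone, so the C3 oxygen must be removed and C4 (with C18 distinguished from C19) and H-5 set by reductive alkylation. C6 is a plain methylene in A6, and the equatorial 6α-hydroxyl would have to be introduced late at a weakly activated position.
- Comparison: the work still needed on C3, C4, C5 and C6 after A6 exceeds the twelve steps the chosen route needs after cyclisation. The chosen route has C18, O6 and the three ring stereocentres in place in 23.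

**Alternative 3:** Only C9–C10 is cut. Hydrogen-atom transfer from an iron hydride (Fe(acac)3, PhSiH3) to the exocyclic methylene on C10 of A7 gives a tertiary radical that adds 6-exo to C9 of the keto-enoate, giving decalin A8.
- For: the conditions are mild and neutral and a radical tolerates the hindrance at C10. A8 already has the C8 ketone, differentiated O6 and O18, and a C9 centre that can epimerise to the equatorial isomer. At C8 it is shorter than the chosen route.
- Against: the difficulty moves into A7, where the contiguous centres C4 (quaternary), C5 and C6 must be set by separate operations. The ring fusion depends on which face of the planar C10 radical is attacked. The trans product requires C20 to become axial and syn to the axial C19 methyl, and nothing in the substrate enforces that over the cis-fused path. The γ-keto enoate with a β-silyloxy ketone is prone to elimination. The chain ends at C12 as an ester, so C13–C16 need alkylation chemistry.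
- Comparison: the cycloaddition builds the same diaxial methyl pair, but there the E alkene fixes C4 against C5 and the ester-endo, tether-anti arrangement with three equatorial tether substituents points to the trans-fused product 23.

Key step: step 15

**Remark (assumption).** The cyclisation substrate carries a 3-(benzyloxy)propyl chain on C9 (C11–C13). The aldehyde-to-alkyne homologation after the cyclisation adds only C14, so a two-carbon chain would leave the side chain one methylene short.

## Route

Step 1
Reactants: 1 (R)-glycidol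
Product: 2 (S)-2-{[(4-methoxybenzyl)oxy]methyl}oxirane
Conditions: NaH, 4-methoxybenzyl chloride, Bu4NI (cat.), DMF, 0 °C to rt
Reagents that add atoms: 4-methoxybenzyl chloride, COc1ccc(CCl)cc1
Why: Williamson etherification of the primary alkoxide; the stereocentre (later C6) is not touched, and the descriptor changes from R to S only because the CIP priorities change.

Step 2
Reactants: 2 (S)-2-{[(4-methoxybenzyl)oxy]methyl}oxirane
Product: 3 (S)-1-[(4-methoxybenzyl)oxy]pent-4-en-2-ol
Conditions: CH2=CHMgBr, CuI (cat.), THF, −40 to −20 °C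
Reagents that add atoms: vinylmagnesium bromide, C=C[Mg]Br
Why: Copper-catalysed Grignard opening of a terminal epoxide at its unsubstituted carbon (SN2); it forms C7–C8 and leaves C6 untouched.

Step 3
Reactants: 3 (S)-1-[(4-methoxybenzyl)oxy]pent-4-en-2-ol
Product: 4 (S)-tert-butyl({1-[(4-methoxybenzyl)oxy]pent-4-en-2-yl}oxy)dimethylsilane
Conditions: TBSCl, imidazole, DMF, rt
Reagents that add atoms: tert-butyldimethylsilyl chloride, CC(C)(C)[Si](C)(C)Cl
Why: Standard imidazole-promoted silylation of a secondary alcohol; the TBS group is meant to stay on O6 until step 26.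

Step 4
Reactants: 4 (S)-tert-butyl({1-[(4-methoxybenzyl)oxy]pent-4-en-2-yl}oxy)dimethylsilane
Product: 6 (S)-3-[(tert-butyldimethylsilyl)oxy]-4-[(4-methoxybenzyl)oxy]butanal, via vicinal diol 5 (not isolated)
Conditions: OsO4 (cat.), NaIO4, 2,6-lutidine, dioxane/H2O, rt
Reagents that add atoms: sodium periodate, [Na+].[O-]I(=O)(=O)=O (oxygen delivered through catalytic OsO4)
Why: Lemieux–Johnson cleavage: the terminal alkene is dihydroxylated and the diol cleaved by periodate in the same flask; PMB and TBS ethers are inert and the lutidine buffer suppresses over-oxidation.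

Step 5
Reactants: 7 5-(benzyloxy)pentanoic acid; 8 (S)-4-benzyloxazolidin-2-one
Product: 10 (S)-4-benzyl-3-[5-(benzyloxy)pentanoyl]oxazolidin-2-one, via mixed pivalic anhydride 9 (not isolated)
Conditions: pivaloyl chloride, Et3N, THF, −20 °C; then 8, LiCl, rt
Reagents that add atoms: none
Why: N-acylation of the oxazolidinone through the mixed anhydride with LiCl activation; attack occurs at the less hindered carbonyl and no stereocentre is formed.

Step 6
Reactants: 10 (S)-4-benzyl-3-[5-(benzyloxy)pentanoyl]oxazolidin-2-one; 6 (S)-3-[(tert-butyldimethylsilyl)oxy]-4-[(4-methoxybenzyl)oxy]butanal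
Product: 12 (S)-4-benzyl-3-{(2S,3R,5S)-2-[3-(benzyloxy)propyl]-5-[(tert-butyldimethylsilyl)oxy]-3-hydroxy-6-[(4-methoxybenzyl)oxy]hexanoyl}oxazolidin-2-one, via dibutylboron Z-enolate 11 (not isolated)
Conditions: Bu2BOTf, Et3N, CH2Cl2, −78 to 0 °C; then 6, −78 to 0 °C; pH 7 buffer, MeOH, H2O2
Reagents that add atoms: none
Why: Evans syn aldol reaction: the Z boron enolate reacts through a closed chair (Zimmerman–Traxler) transition state with the benzyl group of the auxiliary shielding one enolate face, which sets C9 and C8 syn in the required absolute sense; reagent control overrides the remote C6 centre.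

Step 7
Reactants: 12 aldol adduct
Product: 13 (S)-4-benzyl-3-{(2S,3R,5S)-2-[3-(benzyloxy)propyl]-5-[(tert-butyldimethylsilyl)oxy]-6-[(4-methoxybenzyl)oxy]-3-[(triethylsilyl)oxy]hexanoyl}oxazolidin-2-one
Conditions: TESOTf, 2,6-lutidine, CH2Cl2, −78 to 0 °C
Reagents that add atoms: triethylsilyl trifluoromethanesulfonate, CC[Si](CC)(CC)OS(=O)(=O)C(F)(F)F
Why: Silyl triflate silylation of a hindered secondary alcohol; TES is chosen for O8 so that it can be removed beside the TBS ether on O6 in step 19.

Step 8
Reactants: 13 TES-protected imide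
Product: 14 (2R,3R,5S)-2-[3-(benzyloxy)propyl]-5-[(tert-butyldimethylsilyl)oxy]-6-[(4-methoxybenzyl)oxy]-3-[(triethylsilyl)oxy]hexan-1-ol
Conditions: LiBH4, MeOH (2 equiv), THF, 0 °C
Reagents that add atoms: none
Why: Reductive cleavage of the N-acyl oxazolidinone at the exocyclic carbonyl; ethers and silyl ethers are inert and the auxiliary is recovered.

Step 9
Reactants: 14 primary alcohol
Product: 15 (2S,3R,5S)-2-[3-(benzyloxy)propyl]-5-[(tert-butyldimethylsilyl)oxy]-6-[(4-methoxybenzyl)oxy]-3-[(triethylsilyl)oxy]hexanal
Conditions: Dess–Martin periodinane, NaHCO3, CH2Cl2, 0 °C to rt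
Reagents that add atoms: none
Why: Dess–Martin oxidation under buffered, non-basic conditions, so the α-stereocentre C9 should not epimerise and the β-silyloxy group should not eliminate.

Step 10
Reactants: 15 aldehyde
Product: 16 (3R,4R,6S)-3-[3-(benzyloxy)propyl]-6-[(tert-butyldimethylsilyl)oxy]-7-[(4-methoxybenzyl)oxy]-4-[(triethylsilyl)oxy]hept-1-yne
Conditions: dimethyl (1-diazo-2-oxopropyl)phosphonate, K2CO3, MeOH, 0 °C to rt
Reagents that add atoms: dimethyl (1-diazo-2-oxopropyl)phosphonate, COP(=O)(OC)C(=[N+]=[N-])C(C)=O
Why: Seyferth–Gilbert homologation with the Ohira–Bestmann reagent adds C1; the carbonate base at 0 °C is mild enough to leave C9 and the secondary TES ether intact.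

Step 11
Reactants: 16 terminal alkyne
Product: 18 (3E,5R,6R,8S)-5-[3-(benzyloxy)propyl]-8-[(tert-butyldimethylsilyl)oxy]-9-[(4-methoxybenzyl)oxy]-4-methyl-6-[(triethylsilyl)oxy]nona-1,3-diene, via alkenyldimethylalane 17 (not isolated)
Conditions: AlMe3, Cp2ZrCl2, CH2Cl2, 0 °C to rt; then CH2=CHBr, Pd(PPh3)4 (cat.), ZnCl2 (cat.), THF, rt
Reagents that add atoms: trimethylaluminium, C[Al](C)C; vinyl bromide, C=CBr
Why: Negishi zirconium-catalysed methylalumination adds methyl to C10 and aluminium to C1 on the same side, and the palladium-catalysed cross-coupling of the alkenylalane proceeds with retention; C2 therefore ends cis to C20 and trans to C9 (E diene, tether outside).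

Step 12
Reactants: 18 diene PMB ether
Product: 19 (2S,4R,5R,6E)-5-[3-(benzyloxy)propyl]-2-[(tert-butyldimethylsilyl)oxy]-6-methyl-4-[(triethylsilyl)oxy]nona-6,8-dien-1-ol
Conditions: DDQ, CH2Cl2/pH 7 buffer, 0 °C
Reagents that add atoms: none
Why: Oxidative cleavage of the PMB ether by benzylic hydride abstraction and hydrolysis; the benzyl ether reacts far more slowly and the buffer protects the TES ether.

Step 13
Reactants: 19 primary alcohol
Product: 20 (2S,4R,5R,6E)-5-[3-(benzyloxy)propyl]-2-[(tert-butyldimethylsilyl)oxy]-6-methyl-4-[(triethylsilyl)oxy]nona-6,8-dienal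
Conditions: Dess–Martin periodinane, NaHCO3, CH2Cl2, 0 °C
Reagents that add atoms: none
Why: Dess–Martin oxidation; the α-silyloxy aldehyde is to be used directly in step 14 so that C6 does not epimerise.

Step 14
Reactants: 20 α-silyloxy aldehyde; 21 methyl 2-(triphenyl-λ5-phosphanylidene)propanoate
Product: 22 methyl (2E,4S,6R,7R,8E)-7-[3-(benzyloxy)propyl]-4-[(tert-butyldimethylsilyl)oxy]-2,8-dimethyl-6-[(triethylsilyl)oxy]undeca-2,8,10-trienoate
Conditions: PhMe, rt to 60 °C
Reagents that add atoms: none
Why: Wittig olefination with a stabilised α-methyl ylide, which gives the E trisubstituted enoate under neutral conditions; C18 is then cis to H-5 and C19 cis to C6 across C4=C5.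

Step 15
Reactants: 22 triene ester
Product: 23 methyl 13-(benzyloxy)-6α-[(tert-butyldimethylsilyl)oxy]-8α-[(triethylsilyl)oxy]-14,15,16,17-tetranorlabd-1-en-18-oate
Conditions: Me2AlCl (1.5 equiv), CH2Cl2, −40 °C to rt
Reagents that add atoms: none
Why: A concerted, asynchronous [4+2] cycloaddition in which the Me2AlCl-complexed (E)-2-methyl-enoate C4=C5 adds suprafacially across the diene C10=C1–C2=C3, forming C5–C10 and C3–C4; the closest known reaction type is the Lewis-acid-promoted intramolecular Diels–Alder reaction of 1,7,9-decatrienoates to trans-fused octalins. Ring B closes as the six-membered tether ring through C6–C9, and ring A is the new cyclohexene (C1=C2) formed by the cycloaddition itself. C4 and C5 are fixed against each other stereospecifically by the E geometry of the dienophile (C18 cis to H-5, C19 cis to C6). C10 is fixed against C5 by the ester-endo, tether-anti transition state, which puts H-5 and the inside methyl C20 on opposite faces and so gives the trans fusion with C19 and C20 both axial on the β face. The absolute sense comes from the tether: in its chair-like arrangement H-9 eclipses H-1 and H-6 eclipses the C19 methyl (least 1,3-allylic strain at both ends), which leaves the C6 and C8 silyl ethers and the C9 chain equatorial and lets the dienophile reach only the α face of C10. The step needs endo/anti selectivity, which complexation of the ester reinforces, and diene-face selectivity, which the three matched tether stereocentres secure. Reactivity is the weak point, because the cis methyl on C10 disfavours the s-cis diene and the α-methyl deactivates the dienophile; Lewis-acid activation at low temperature is therefore preferred to heating, where a 1,5-hydrogen shift from C20 could consume the diene.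

Step 16
Reactants: 23 cycloadduct
Product: 24 methyl 6α-[(tert-butyldimethylsilyl)oxy]-13-hydroxy-8α-[(triethylsilyl)oxy]-14,15,16,17-tetranorlabdan-18-oate
Conditions: H2 (1 atm), Pd/C, EtOAc, rt
Reagents that add atoms: none
Why: Heterogeneous hydrogenation of the cis-disubstituted C1=C2 and hydrogenolysis of the benzyl ether in one operation; in ethyl acetate the TES ether is retained and no stereocentre is formed.

Step 17
Reactants: 24 primary alcohol
Product: 25 methyl 6α-[(tert-butyldimethylsilyl)oxy]-13-oxo-8α-[(triethylsilyl)oxy]-14,15,16,17-tetranorlabdan-18-oate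
Conditions: Dess–Martin periodinane, NaHCO3, CH2Cl2, rt
Reagents that add atoms: none
Why: Dess–Martin oxidation of the unhindered primary alcohol at C13; silyl ethers and the ester are inert.

Step 18
Reactants: 25 aldehyde
Product: 26 methyl 6α-[(tert-butyldimethylsilyl)oxy]-8α-[(triethylsilyl)oxy]-15,16,17-trinorlabd-13-yn-18-oate
Conditions: dimethyl (1-diazo-2-oxopropyl)phosphonate, K2CO3, MeOH, 0 °C to rt
Reagents that add atoms: dimethyl (1-diazo-2-oxopropyl)phosphonate, COP(=O)(OC)C(=[N+]=[N-])C(C)=O
Why: Seyferth–Gilbert homologation (Ohira–Bestmann reagent) adds C14; the hindered C18 methyl ester meets only methanol and carbonate, which cannot change it.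

Step 19
Reactants: 26 TES ether
Product: 27 methyl 6α-[(tert-butyldimethylsilyl)oxy]-8α-hydroxy-15,16,17-trinorlabd-13-yn-18-oate
Conditions: PPTS (cat.), MeOH/CH2Cl2, 0 °C to rt
Reagents that add atoms: none
Why: Acid-catalysed methanolysis cleaves the secondary TES ether much faster than the hindered secondary TBS ether on O6.

Step 20
Reactants: 27 secondary alcohol
Product: 28 methyl 6α-[(tert-butyldimethylsilyl)oxy]-8-oxo-15,16,17-trinorlabd-13-yn-18-oate
Conditions: Dess–Martin periodinane, NaHCO3, CH2Cl2, rt
Reagents that add atoms: none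
Why: Dess–Martin oxidation to the C8 ketone; C9 already carries its chain equatorial, the stable configuration, so epimerisation is not a concern.

Step 21
Reactants: 28 C8 ketone
Product: 29 methyl 6α-[(tert-butyldimethylsilyl)oxy]-15,16-dinorlabd-8(17)-en-13-yn-18-oate
Conditions: Zn, CH2Br2, TiCl4, THF/CH2Cl2, 0 °C to rt
Reagents that add atoms: dibromomethane, BrCBr
Why: Takai–Lombardo methylenation with the geminal dimetallic methylene reagent; it is non-basic, so enolisation, β-elimination of the C6 silyloxy group and attack on the ester are not expected.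

Step 22
Reactants: 29 methyl ester
Product: 30 6α-[(tert-butyldimethylsilyl)oxy]-15,16-dinorlabd-8(17)-en-13-yn-18-ol
Conditions: LiAlH4, THF, 0 °C to rt
Reagents that add atoms: none
Why: Hydride reduction of the hindered ester (no α-hydrogen) to the neopentyl alcohol; the isolated alkene, the alkyne and the TBS ether are inert to LiAlH4.

Step 23
Reactants: 30 C18 alcohol
Product: 31 6α-[(tert-butyldimethylsilyl)oxy]-15,16-dinorlabd-8(17)-en-13-yn-18-yl benzoate
Conditions: benzoyl chloride, pyridine, DMAP (cat.), CH2Cl2, rt
Reagents that add atoms: benzoyl chloride, O=C(Cl)c1ccccc1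
Why: DMAP-catalysed acylation of the only free hydroxyl; the benzoate is introduced after all steps that use basic methanol or hydride.

Step 24
Reactants: 31 terminal alkyne
Product: 33 allyl 18-(benzoyloxy)-6α-[(tert-butyldimethylsilyl)oxy]-16-norlabd-8(17)-en-13-yn-15-oate, via lithium acetylide 32 (not isolated)
Conditions: LiN(SiMe3)2, THF, −78 °C; then allyl chloroformate, −78 to −40 °C
Reagents that add atoms: allyl chloroformate, C=CCOC(Cl)=O
Why: Deprotonation of the terminal alkyne by a non-nucleophilic amide base and C-acylation of the acetylide by the chloroformate forms C14–C15; at −78 °C neither the base nor the acetylide should add to the distant benzoate.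

Step 25
Reactants: 33 allyl ynoate
Product: 35 allyl (13Z)-18-(benzoyloxy)-6α-[(tert-butyldimethylsilyl)oxy]labda-8(17),13-dien-15-oate, via alkenylcuprate 34 (not isolated)
Conditions: Me2CuLi (from MeLi, CuI), THF, −78 °C; NH4Cl (aq) at −78 °C
Reagents that add atoms: lithium dimethylcuprate, [Li+].C[Cu-]C
Why: Conjugate syn-carbocupration of an ynoate: methyl adds to C13 and copper to C14 on the same side, and protonation at −78 °C occurs with retention, so C12 and C15 end cis (13Z); benzoate and allyl ester are not attacked at this temperature.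

Step 26
Reactants: 35 TBS ether
Product: 36 allyl (13Z)-18-(benzoyloxy)-6α-hydroxylabda-8(17),13-dien-15-oate
Conditions: HF·pyridine, pyridine, THF, 0 °C to rt
Reagents that add atoms: none
Why: Fluoride-mediated desilylation under buffered, slightly acidic conditions, where migration of the benzoate to O6 (a base-promoted process) and migration of the exocyclic alkene are not expected.

Step 27
Reactants: 36 allyl ester
Product: 37 (13Z)-18-(benzoyloxy)-6α-hydroxylabda-8(17),13-dien-15-oic acid (CNP0304840.1)
Conditions: Pd(PPh3)4 (cat.), morpholine, THF, rt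
Reagents that add atoms: none
Why: Tsuji–Trost deallylation: zerovalent palladium ionises the allyl ester and morpholine traps the allyl fragment; the benzoate, both alkenes and the Z geometry are not affected.

## Compound list

1 | (R)-glycidol | OC[C@@H]1CO1 | starting material
2 | (S)-2-{[(4-methoxybenzyl)oxy]methyl}oxirane | COc1ccc(COC[C@@H]2CO2)cc1 | intermediate
3 | (S)-1-[(4-methoxybenzyl)oxy]pent-4-en-2-ol | C=CC[C@H](O)COCc1ccc(OC)cc1 | intermediate
4 | (S)-tert-butyl({1-[(4-methoxybenzyl)oxy]pent-4-en-2-yl}oxy)dimethylsilane | C=CC[C@H](O[Si](C)(C)C(C)(C)C)COCc1ccc(OC)cc1 | intermediate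
5 | (4S)-4-[(tert-butyldimethylsilyl)oxy]-5-[(4-methoxybenzyl)oxy]pentane-1,2-diol (both C2 epimers, not isolated) | OCC(O)C[C@H](O[Si](C)(C)C(C)(C)C)COCc1ccc(OC)cc1 | intermediate
6 | (S)-3-[(tert-butyldimethylsilyl)oxy]-4-[(4-methoxybenzyl)oxy]butanal | O=CC[C@H](O[Si](C)(C)C(C)(C)C)COCc1ccc(OC)cc1 | intermediate
7 | 5-(benzyloxy)pentanoic acid | OC(=O)CCCCOCc1ccccc1 | starting material
8 | (S)-4-benzyloxazolidin-2-one | O=C1N[C@@H](Cc2ccccc2)CO1 | starting material
9 | 5-(benzyloxy)pentanoic pivalic anhydride (not isolated) | CC(C)(C)C(=O)OC(=O)CCCCOCc1ccccc1 | intermediate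
10 | (S)-4-benzyl-3-[5-(benzyloxy)pentanoyl]oxazolidin-2-one | O=C(CCCCOCc1ccccc1)N1[C@@H](Cc2ccccc2)COC1=O | intermediate
11 | dibutylboron Z-enolate of 10 (not isolated) | CCCCB(CCCC)O/C(=C\CCCOCc1ccccc1)N1[C@@H](Cc2ccccc2)COC1=O | intermediate
12 | (S)-4-benzyl-3-{(2S,3R,5S)-2-[3-(benzyloxy)propyl]-5-[(tert-butyldimethylsilyl)oxy]-3-hydroxy-6-[(4-methoxybenzyl)oxy]hexanoyl}oxazolidin-2-one | O=C([C@@H](CCCOCc1ccccc1)[C@H](O)C[C@H](O[Si](C)(C)C(C)(C)C)COCc1ccc(OC)cc1)N1[C@@H](Cc2ccccc2)COC1=O | intermediate
13 | (S)-4-benzyl-3-{(2S,3R,5S)-2-[3-(benzyloxy)propyl]-5-[(tert-butyldimethylsilyl)oxy]-6-[(4-methoxybenzyl)oxy]-3-[(triethylsilyl)oxy]hexanoyl}oxazolidin-2-one | O=C([C@@H](CCCOCc1ccccc1)[C@H](O[Si](CC)(CC)CC)C[C@H](O[Si](C)(C)C(C)(C)C)COCc1ccc(OC)cc1)N1[C@@H](Cc2ccccc2)COC1=O | intermediate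
14 | (2R,3R,5S)-2-[3-(benzyloxy)propyl]-5-[(tert-butyldimethylsilyl)oxy]-6-[(4-methoxybenzyl)oxy]-3-[(triethylsilyl)oxy]hexan-1-ol | OC[C@@H](CCCOCc1ccccc1)[C@H](O[Si](CC)(CC)CC)C[C@H](O[Si](C)(C)C(C)(C)C)COCc1ccc(OC)cc1 | intermediate
15 | (2S,3R,5S)-2-[3-(benzyloxy)propyl]-5-[(tert-butyldimethylsilyl)oxy]-6-[(4-methoxybenzyl)oxy]-3-[(triethylsilyl)oxy]hexanal | O=C[C@@H](CCCOCc1ccccc1)[C@H](O[Si](CC)(CC)CC)C[C@H](O[Si](C)(C)C(C)(C)C)COCc1ccc(OC)cc1 | intermediate
16 | (3R,4R,6S)-3-[3-(benzyloxy)propyl]-6-[(tert-butyldimethylsilyl)oxy]-7-[(4-methoxybenzyl)oxy]-4-[(triethylsilyl)oxy]hept-1-yne | C#C[C@@H](CCCOCc1ccccc1)[C@H](O[Si](CC)(CC)CC)C[C@H](O[Si](C)(C)C(C)(C)C)COCc1ccc(OC)cc1 | intermediate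
17 | (E)-alkenyldimethylalane from 16, Al on C1 cis to the C20 methyl (not isolated) | C[Al](C)/C=C(\C)[C@@H](CCCOCc1ccccc1)[C@H](O[Si](CC)(CC)CC)C[C@H](O[Si](C)(C)C(C)(C)C)COCc1ccc(OC)cc1 | intermediate
18 | (3E,5R,6R,8S)-5-[3-(benzyloxy)propyl]-8-[(tert-butyldimethylsilyl)oxy]-9-[(4-methoxybenzyl)oxy]-4-methyl-6-[(triethylsilyl)oxy]nona-1,3-diene | C=C/C=C(\C)[C@@H](CCCOCc1ccccc1)[C@H](O[Si](CC)(CC)CC)C[C@H](O[Si](C)(C)C(C)(C)C)COCc1ccc(OC)cc1 | intermediate
19 | (2S,4R,5R,6E)-5-[3-(benzyloxy)propyl]-2-[(tert-butyldimethylsilyl)oxy]-6-methyl-4-[(triethylsilyl)oxy]nona-6,8-dien-1-ol | C=C/C=C(\C)[C@@H](CCCOCc1ccccc1)[C@H](O[Si](CC)(CC)CC)C[C@H](O[Si](C)(C)C(C)(C)C)CO | intermediate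
20 | (2S,4R,5R,6E)-5-[3-(benzyloxy)propyl]-2-[(tert-butyldimethylsilyl)oxy]-6-methyl-4-[(triethylsilyl)oxy]nona-6,8-dienal | C=C/C=C(\C)[C@@H](CCCOCc1ccccc1)[C@H](O[Si](CC)(CC)CC)C[C@H](O[Si](C)(C)C(C)(C)C)C=O | intermediate
21 | methyl 2-(triphenyl-λ5-phosphanylidene)propanoate | COC(=O)C(C)=P(c1ccccc1)(c1ccccc1)c1ccccc1 | starting material
22 | methyl (2E,4S,6R,7R,8E)-7-[3-(benzyloxy)propyl]-4-[(tert-butyldimethylsilyl)oxy]-2,8-dimethyl-6-[(triethylsilyl)oxy]undeca-2,8,10-trienoate | C=C/C=C(\C)[C@@H](CCCOCc1ccccc1)[C@H](O[Si](CC)(CC)CC)C[C@H](O[Si](C)(C)C(C)(C)C)/C=C(\C)C(=O)OC | intermediate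
23 | methyl 13-(benzyloxy)-6α-[(tert-butyldimethylsilyl)oxy]-8α-[(triethylsilyl)oxy]-14,15,16,17-tetranorlabd-1-en-18-oate | CC[Si](CC)(CC)O[C@@H]1C[C@H](O[Si](C)(C)C(C)(C)C)[C@H]2[C@](C)(C(=O)OC)CC=C[C@]2(C)[C@H]1CCCOCc1ccccc1 | intermediate
24 | methyl 6α-[(tert-butyldimethylsilyl)oxy]-13-hydroxy-8α-[(triethylsilyl)oxy]-14,15,16,17-tetranorlabdan-18-oate | CC[Si](CC)(CC)O[C@@H]1C[C@H](O[Si](C)(C)C(C)(C)C)[C@H]2[C@](C)(C(=O)OC)CCC[C@]2(C)[C@H]1CCCO | intermediate
25 | methyl 6α-[(tert-butyldimethylsilyl)oxy]-13-oxo-8α-[(triethylsilyl)oxy]-14,15,16,17-tetranorlabdan-18-oate | CC[Si](CC)(CC)O[C@@H]1C[C@H](O[Si](C)(C)C(C)(C)C)[C@H]2[C@](C)(C(=O)OC)CCC[C@]2(C)[C@H]1CCC=O | intermediate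
26 | methyl 6α-[(tert-butyldimethylsilyl)oxy]-8α-[(triethylsilyl)oxy]-15,16,17-trinorlabd-13-yn-18-oate | CC[Si](CC)(CC)O[C@@H]1C[C@H](O[Si](C)(C)C(C)(C)C)[C@H]2[C@](C)(C(=O)OC)CCC[C@]2(C)[C@H]1CCC#C | intermediate
27 | methyl 6α-[(tert-butyldimethylsilyl)oxy]-8α-hydroxy-15,16,17-trinorlabd-13-yn-18-oate | O[C@@H]1C[C@H](O[Si](C)(C)C(C)(C)C)[C@H]2[C@](C)(C(=O)OC)CCC[C@]2(C)[C@H]1CCC#C | intermediate
28 | methyl 6α-[(tert-butyldimethylsilyl)oxy]-8-oxo-15,16,17-trinorlabd-13-yn-18-oate | O=C1C[C@H](O[Si](C)(C)C(C)(C)C)[C@H]2[C@](C)(C(=O)OC)CCC[C@]2(C)[C@H]1CCC#C | intermediate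
29 | methyl 6α-[(tert-butyldimethylsilyl)oxy]-15,16-dinorlabd-8(17)-en-13-yn-18-oate | C=C1C[C@H](O[Si](C)(C)C(C)(C)C)[C@H]2[C@](C)(C(=O)OC)CCC[C@]2(C)[C@H]1CCC#C | intermediate
30 | 6α-[(tert-butyldimethylsilyl)oxy]-15,16-dinorlabd-8(17)-en-13-yn-18-ol | C=C1C[C@H](O[Si](C)(C)C(C)(C)C)[C@H]2[C@](C)(CO)CCC[C@]2(C)[C@H]1CCC#C | intermediate
31 | 6α-[(tert-butyldimethylsilyl)oxy]-15,16-dinorlabd-8(17)-en-13-yn-18-yl benzoate | C=C1C[C@H](O[Si](C)(C)C(C)(C)C)[C@H]2[C@](C)(COC(=O)c3ccccc3)CCC[C@]2(C)[C@H]1CCC#C | intermediate
32 | lithium acetylide of 31 (not isolated) | C=C1C[C@H](O[Si](C)(C)C(C)(C)C)[C@H]2[C@](C)(COC(=O)c3ccccc3)CCC[C@]2(C)[C@H]1CCC#C[Li] | intermediate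
33 | allyl 18-(benzoyloxy)-6α-[(tert-butyldimethylsilyl)oxy]-16-norlabd-8(17)-en-13-yn-15-oate | C=C1C[C@H](O[Si](C)(C)C(C)(C)C)[C@H]2[C@](C)(COC(=O)c3ccccc3)CCC[C@]2(C)[C@H]1CCC#CC(=O)OCC=C | intermediate
34 | lithium alkenyl(methyl)cuprate from 33, Cu on C14 cis to the C16 methyl (not isolated) | C=C1C[C@H](O[Si](C)(C)C(C)(C)C)[C@H]2[C@](C)(COC(=O)c3ccccc3)CCC[C@]2(C)[C@H]1CC/C(C)=C(/[Cu-]C)C(=O)OCC=C.[Li+] | intermediate
35 | allyl (13Z)-18-(benzoyloxy)-6α-[(tert-butyldimethylsilyl)oxy]labda-8(17),13-dien-15-oate | C=C1C[C@H](O[Si](C)(C)C(C)(C)C)[C@H]2[C@](C)(COC(=O)c3ccccc3)CCC[C@]2(C)[C@H]1CC/C(C)=C\C(=O)OCC=C | intermediate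
36 | allyl (13Z)-18-(benzoyloxy)-6α-hydroxylabda-8(17),13-dien-15-oate | C=C1C[C@H](O)[C@H]2[C@](C)(COC(=O)c3ccccc3)CCC[C@]2(C)[C@H]1CC/C(C)=C\C(=O)OCC=C | intermediate
37 | (13Z)-18-(benzoyloxy)-6α-hydroxylabda-8(17),13-dien-15-oic acid (CNP0304840.1) | C=C1C[C@H](O)[C@H]2[C@](C)(COC(=O)c3ccccc3)CCC[C@]2(C)[C@H]1CC/C(C)=C\C(=O)O | target

## Step count and risk

Total: 27 steps. Longest linear sequence: 26 steps, from 1 through steps 1–4 and 6–27; step 5 is the one-step branch that supplies imide 10.

**Step 15 (key step).** The cycloaddition may be too slow, because the cis methyl on C10 destabilises the s-cis diene and the α-methyl lowers the reactivity of the dienophile. Forcing it thermally (toluene, 160 °C, a change of conditions only) invites a 1,5-hydrogen shift from C20 into the diene. With the Lewis acid, cationic isomerisation of the diene, loss of the TES ether or erosion of the endo preference are the likely failures. Fallback: change the activating group to an aldehyde, which is a much better dienophile. Setting out from 22, reduction with iBu2AlH gives the allylic alcohol F1 and MnO2 gives the enal F2. Its cycloaddition (Me2AlCl, −78 °C) should give the C18 aldehyde F3 through the same transition state. Oxidation with NaClO2 gives the acid F4, and Me3SiCHN2 returns to the route at 23.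

**Step 11.** The four ether oxygens can bind AlMe3 and leave the carbometalation incomplete, and transfer from aluminium to palladium may be inefficient in a one-flask process. Fallback: from 16, quench the alkenylalane with iodine to isolate the (E)-alkenyl iodide F5 and use it as the electrophile in a Stille coupling with tributyl(vinyl)stannane (Pd2(dba)3, AsPh3), returning at 18.

**Step 12.** DDQ may attack the electron-rich diene by oxidation or cycloaddition, and the acidic hydroquinone may remove the TES ether. Fallback: take the PMB group off before the diene exists. From 16 through iodide F5, DDQ gives the iodo alcohol F6, Dess–Martin oxidation the iodo aldehyde F7, and Wittig reaction with 21 the iodo enoate F8. Stille vinylation as above then returns at 22, so the diene is formed directly before the key step.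

**Step 21.** Methylene transfer to the C8 carbonyl, which is flanked by C9 and lies under C20, may be sluggish, and the titanium Lewis acid may promote β-elimination of the C6 silyloxy group. Fallback: a two-step Peterson olefination. From 28, addition of Me3SiCH2Li with CeCl3 gives the β-hydroxysilane F9, and KH induces the elimination, returning at 29.

**Step 24.** Deprotonation by the amide base may be incomplete, or the acetylide may transfer onto the benzoate carbonyl. Fallback: carboxylation through a silver acetylide. From 31, AgI (cat.), Cs2CO3 and CO2 (1 atm) in DMF give the caesium alkynoate F10, which is alkylated with allyl bromide in the same flask, returning at 33.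

## Further compounds

F1 | step 15 | (2E,4S,6R,7R,8E)-7-[3-(benzyloxy)propyl]-4-[(tert-butyldimethylsilyl)oxy]-2,8-dimethyl-6-[(triethylsilyl)oxy]undeca-2,8,10-trien-1-ol | C=C/C=C(\C)[C@@H](CCCOCc1ccccc1)[C@H](O[Si](CC)(CC)CC)C[C@H](O[Si](C)(C)C(C)(C)C)/C=C(\C)CO
F2 | step 15 | (2E,4S,6R,7R,8E)-7-[3-(benzyloxy)propyl]-4-[(tert-butyldimethylsilyl)oxy]-2,8-dimethyl-6-[(triethylsilyl)oxy]undeca-2,8,10-trienal | C=C/C=C(\C)[C@@H](CCCOCc1ccccc1)[C@H](O[Si](CC)(CC)CC)C[C@H](O[Si](C)(C)C(C)(C)C)/C=C(\C)C=O
F3 | step 15 | 13-(benzyloxy)-6α-[(tert-butyldimethylsilyl)oxy]-8α-[(triethylsilyl)oxy]-14,15,16,17-tetranorlabd-1-en-18-al | CC[Si](CC)(CC)O[C@@H]1C[C@H](O[Si](C)(C)C(C)(C)C)[C@H]2[C@](C)(C=O)CC=C[C@]2(C)[C@H]1CCCOCc1ccccc1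
F4 | step 15 | 13-(benzyloxy)-6α-[(tert-butyldimethylsilyl)oxy]-8α-[(triethylsilyl)oxy]-14,15,16,17-tetranorlabd-1-en-18-oic acid | CC[Si](CC)(CC)O[C@@H]1C[C@H](O[Si](C)(C)C(C)(C)C)[C@H]2[C@](C)(C(=O)O)CC=C[C@]2(C)[C@H]1CCCOCc1ccccc1
F5 | step 11 | (E)-alkenyl iodide from 16 (iodine on C1, cis to the C20 methyl) | I/C=C(\C)[C@@H](CCCOCc1ccccc1)[C@H](O[Si](CC)(CC)CC)C[C@H](O[Si](C)(C)C(C)(C)C)COCc1ccc(OC)cc1
F6 | step 12 | iodo alcohol (F5 without the PMB group) | I/C=C(\C)[C@@H](CCCOCc1ccccc1)[C@H](O[Si](CC)(CC)CC)C[C@H](O[Si](C)(C)C(C)(C)C)CO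
F7 | step 12 | iodo aldehyde (C5 aldehyde of F6) | I/C=C(\C)[C@@H](CCCOCc1ccccc1)[C@H](O[Si](CC)(CC)CC)C[C@H](O[Si](C)(C)C(C)(C)C)C=O
F8 | step 12 | iodo enoate (22 with iodine in place of the vinyl group on C1) | I/C=C(\C)[C@@H](CCCOCc1ccccc1)[C@H](O[Si](CC)(CC)CC)C[C@H](O[Si](C)(C)C(C)(C)C)/C=C(\C)C(=O)OC
F9 | step 21 | methyl 6α-[(tert-butyldimethylsilyl)oxy]-8-hydroxy-8-[(trimethylsilyl)methyl]-15,16,17-trinorlabd-13-yn-18-oate (C8 configuration immaterial) | C[Si](C)(C)CC1(O)C[C@H](O[Si](C)(C)C(C)(C)C)[C@H]2[C@](C)(C(=O)OC)CCC[C@]2(C)[C@H]1CCC#C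
F10 | step 24 | caesium 18-(benzoyloxy)-6α-[(tert-butyldimethylsilyl)oxy]-16-norlabd-8(17)-en-13-yn-15-oate | C=C1C[C@H](O[Si](C)(C)C(C)(C)C)[C@H]2[C@](C)(COC(=O)c3ccccc3)CCC[C@]2(C)[C@H]1CCC#CC(=O)[O-].[Cs+]
A1 | alternative 1 | ring A enol lactone diene, 4,7a-dimethyl-3-methylidene-5,6,7,7a-tetrahydro-2-benzofuran-1(3H)-one with C4 configured as in the target | C=C1OC(=O)[C@]2(C)CCCC(C)=C12
A2 | alternative 1 | ethyl buta-2,3-dienoate | C=C=CC(=O)OCC
A3 | alternative 1 | tricyclic adduct (C5=C6 enol lactone, exocyclic C8=C17, ethyl ester on C9, quaternary C10) | C=C1CC2=C3[C@](C)(C(=O)O2)CCC[C@]3(C)[C@H]1C(=O)OCC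
A4 | alternative 2 | (R)-4-[(tert-butyldimethylsilyl)oxy]-2-methylcyclohex-2-en-1-one | CC1=C[C@H](O[Si](C)(C)C(C)(C)C)CCC1=O
A5 | alternative 2 | (E)-(1-iodopent-2-en-3-yl)trimethylsilane | IC/C=C(/[Si](C)(C)C)CC
A6 | alternative 2 | 2,2,3-trisubstituted cyclohexanone (ring B with C8, C9 and C10 set) | O=C1CC[C@@H](O[Si](C)(C)C(C)(C)C)[C@H](C=C)[C@@]1(C)C/C=C(/[Si](C)(C)C)CC
A7 | alternative 3 | ring A methylenecyclohexane carrying on C5 the chain C6(OTBS)–C7–C8(=O)–C9=C11–C12 methyl ester | C=C1CCC[C@@](C)(CO[Si](c2ccccc2)(c2ccccc2)C(C)(C)C)[C@@H]1[C@@H](O[Si](C)(C)C(C)(C)C)CC(=O)/C=C/C(=O)OC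
A8 | alternative 3 | 8-oxo trans-decalin with quaternary C10 and a C11–C12 methyl ester | O=C1C[C@H](O[Si](C)(C)C(C)(C)C)[C@H]2[C@](C)(CO[Si](c3ccccc3)(c3ccccc3)C(C)(C)C)CCC[C@]2(C)[C@H]1CC(=O)OC
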